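The readings are calculated from invented constants.

One ratio of the rate constants can be read from the end points of these runs, and I carry that ratio to this flask.

all flasks: L 0.19 M

| flask | X | Z | remark | time |
|---|---|---|---|---|
| larch | 0.342 M | 0.19 M | run made earlier |  |
| alder | 0.342 M | 0.43 M | run made earlier |  |
| birch | 0.17 M | 0.285 M | run made earlier |  |
| flask | 0.342 M | 0.285 M |  | 15 d |

| run | time / d | J / % | L / % |
|---|---|---|---|
| larch | 1.25 | 28.6 | 35.7 |
| larch | 1.67 | 29.7 | 36.2 |
| larch | 3.00 | 33.2 | 35.5 |
| larch | 4.00 | 34.2 | 32.9 |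
| larch | 6.00 | 31.9 | 32.7 |
| larch | 10.0 | 32.5 | 35.0 |
| larch | 15.0 | 33.1 | 34.1 |
| alder | 0.833 | 58.4 | 9.2 |
| alder | 2.50 | 93.0 | 1.2 |
| alder | 4.00 | 100.3 | 0 |
| alder | 6.00 | 101.9 | 0 |
| alder | 10.0 | 99.5 | 1.4 |
| alder | 12.0 | 98.6 | 0 |
| alder | 15.0 | 99.0 | 0.6 |
| birch | 1.25 | 26.4 | 14.7 |
| birch | 2.50 | 36.5 | 4.2 |
| birch | 4.00 | 42.7 | 3.5 |
| birch | 8.00 | 48.1 | 1.8 |
| birch | 15.0 | 49.8 | 1.9 |

(each reading ± 1 percentage point)

- the reaction counts as stopped when no species that holds the L changes by six tenths of a point or more over the second half of the time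

- the state of affairs at 15 d: stopped, and by what, or still going (all of L has reacted / Z has run out first / X has run out first / it is still moving / forward and back rates have come level)
- J at 15 d, in percent of the L charged

In larch at 15.0 d, L lost plus J comes to 99.0% of L, and the Z charged was 100%. So I book one Z per L lost, one more Z per J, and assume one X per J. The flask holds E = 1.50 Z per L, so when Z is gone, J is E − 1 + d, where d is the L left.

One of us says L takes its Z first, as birch suggests with L at 1.9%. Then d is nil and J is 50.0%.

The other points to larch, which kept 34.1% of its L. L and X race for Z, cZ cancels from the two rates, and so the fraction of L left equals the fraction of X left raised to the power S. Here S, the selectivity factor, is the rate constant of L with Z over that of X with Z; larch reads 5.29, and birch, more roughly, 4.87.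

Now only the correction d needs reckoning. The first view's X left, 72.2%, gives d = 17.9%. Fed back, that gives 8.17%. Feeding in the mean gives 10.2%, and one more mean settles near 10.9%. My J is 60.9%.

The forecast reads Z has run out first and J 61%, noting that “X would allow J up to 100%”.

The flask gives Z has run out first, with J at 60.4%.

    Z + X → G (k = 0.0962 /M/h)
    L + Z → Q (k = 0.531 /M/h)
    Q + G → J (k = 5.18 /M/h)

In the flask, Z was down to 11.2% by 1.50 d, and Q + G → J had 95% of its turnover behind it by 3.00 d. From 7.50 d, with Z at 0.0848%, L stood at 10.5% and Q at 29.2%. The X left, 66.4%, put through S gives L 11.5%; the flask holds 10.4%.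

With 0.11 M of L, the first view's X left is 48.8%, and the correction brings L to 2.08%, so J is near 97.9%. Computed, L is 1.80% and J 98.2%: there the first view holds.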